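Ring B, the 8-benzoylphloroglucinol ring of the chroman-2-one, carries oxygen at C5, C7 and C8a and an acyl group at C8, the pattern of a folded polyketide. The route therefore cuts the C8–C8a bond: a fully substituted 2-pyranone whose lactone carbonyl is the future C8a and whose 6-phenacyl carbon is the future C8 is opened by methoxide and recloses by Claisen condensation, so that one operation turns the pyranone into aromatic ring B with the benzoyl group in place. The precursor already holds the C4 stereocentre (R, set by carbene catalysis), the C6 prenyl group and a MOM ether on the future O5, which later forces the lactone onto the C8a oxygen.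

Key step: step 6

Assumption: the antipode of the aminoindanol-derived triazolium salt that leads to the (R) series is used; both antipodes are commercial, and the sense of induction is to be confirmed at compound 4 before material is carried forward.

Locants C4, C4a, C5–C8 and C8a are those of the chroman-2-one target; pyranone locants are marked as such.

Step 1
Reactants: 1 4-hydroxy-6-methyl-2H-pyran-2-one; 2 (E)-cinnamaldehyde
Product: 4 methyl (3R)-3-(4-hydroxy-6-methyl-2-oxo-2H-pyran-3-yl)-3-phenylpropanoate, via bicyclic enol lactone 3 (not isolated)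
Conditions: aminoindanol-derived N-mesityl triazolium chloride (10 mol %), 3,3',5,5'-tetra-tert-butyldiphenoquinone (1.2 equiv), K2CO3 (20 mol %), 4 Å MS, toluene, rt; then MeOH, rt
Reagents that add atoms: methanol, CO
Why: Oxidative carbene catalysis turns 2 into an α,β-unsaturated acyl azolium, pyranone C3 of 1 adds to it in a Michael sense on the face left open by the aminoindanol backbone (this sets the future C4 as R), acyl transfer to the neighbouring oxygen releases the carbene, and the strained enol lactone 3 is methanolysed in the same flask to 4.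

Step 2
Reactants: 4 methyl (3R)-3-(4-hydroxy-6-methyl-2-oxo-2H-pyran-3-yl)-3-phenylpropanoate
Product: 5 methyl (3R)-3-[4-(methoxymethoxy)-6-methyl-2-oxo-2H-pyran-3-yl]-3-phenylpropanoate
Conditions: MOMCl (1.3 equiv), i-Pr2NEt (2 equiv), CH2Cl2, 0 °C → rt
Reagents that add atoms: chloromethyl methyl ether, COCCl
Why: O-Alkylation of the preformed ammonium pyranolate with the hard electrophile MOMCl should give the 4-alkoxy-2-pyranone, which marks this oxygen (the future O5) as the protected one and removes the acidic OH before the base steps.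

Step 3
Reactants: 5 methyl (3R)-3-[4-(methoxymethoxy)-6-methyl-2-oxo-2H-pyran-3-yl]-3-phenylpropanoate
Product: 6 methyl (3R)-3-[5-bromo-4-(methoxymethoxy)-6-methyl-2-oxo-2H-pyran-3-yl]-3-phenylpropanoate
Conditions: NBS (1.05 equiv), MeCN, 0 °C → rt, dark
Reagents that add atoms: N-bromosuccinimide, O=C1CCC(=O)N1Br
Why: Electrophilic bromination (addition–elimination) at pyranone C5, the only unsubstituted ring carbon and the β-carbon of the ring enol ether, under ionic light-excluded conditions that avoid radical attack at the 6-methyl group or the benzylic C–H.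

Step 4
Reactants: 6 methyl (3R)-3-[5-bromo-4-(methoxymethoxy)-6-methyl-2-oxo-2H-pyran-3-yl]-3-phenylpropanoate; 7 tributyl(3-methylbut-2-en-1-yl)stannane
Product: 8 methyl (3R)-3-[4-(methoxymethoxy)-6-methyl-5-(3-methylbut-2-en-1-yl)-2-oxo-2H-pyran-3-yl]-3-phenylpropanoate
Conditions: Pd(PPh3)4 (10 mol %), CuI (20 mol %), DMF, 90 °C
Reagents that add atoms: none
Why: Stille coupling at the C5–Br bond (oxidative addition of zerovalent palladium, CuI-assisted transmetallation, reductive elimination at the primary prenyl terminus); the stannane is preferred to an allylboronate because it transfers prenyl mainly without allylic transposition, under neutral conditions that spare the MOM acetal and the esters.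

Step 5
Reactants: 8 methyl (3R)-3-[4-(methoxymethoxy)-6-methyl-5-(3-methylbut-2-en-1-yl)-2-oxo-2H-pyran-3-yl]-3-phenylpropanoate; 9 N-methoxy-N-methylbenzamide
Product: 10 methyl (3R)-3-[4-(methoxymethoxy)-5-(3-methylbut-2-en-1-yl)-2-oxo-6-(2-oxo-2-phenylethyl)-2H-pyran-3-yl]-3-phenylpropanoate
Conditions: LiN(SiMe3)2 (1.1 equiv), THF, −78 °C; then 9 (1.3 equiv), −78 → −20 °C; AcOH quench
Reagents that add atoms: none
Why: Vinylogous deprotonation of the 6-methyl group, the only C–H whose anion is conjugated through the ring to the lactone carbonyl, followed by Weinreb ketone synthesis; the chelated tetrahedral adduct persists until the quench, so one equivalent of base suffices and the ester α-CH2 and the benzylic methine are left alone.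

Step 6
Reactants: 10 methyl (3R)-3-[4-(methoxymethoxy)-5-(3-methylbut-2-en-1-yl)-2-oxo-6-(2-oxo-2-phenylethyl)-2H-pyran-3-yl]-3-phenylpropanoate
Product: 12 methyl (3R)-3-[3-benzoyl-2,4-dihydroxy-6-(methoxymethoxy)-5-(3-methylbut-2-en-1-yl)phenyl]-3-phenylpropanoate, via ring-opened diketo diester 11 (not isolated)
Conditions: Mg(OMe)2 (4 equiv), MeOH, 65 °C; cold dilute aq. HCl to pH 4
Reagents that add atoms: none
Why: Methoxide adds to the lactone carbonyl of 10 (the future C8a) and the ring opens to diketo diester 11, an enoate that is E by the sequence rules yet keeps the new ester cis to the diketone chain because both were ring members; the magnesium-chelated enolate of the benzoyl-flanked methylene (future C8) then attacks that ester, methoxide leaves, and the cyclohexadienone enolises to the arene. This is the base-induced Claisen recyclisation of 6-(2-oxoalkyl)-4-oxy-2-pyranones to acylphloroglucinols, applied here to a fully substituted case. Ring B closes in a 6-(enolexo)-exo-trig mode at the C8–C8a bond. No stereocentre is created, and the C4 centre should be safe because its hydrogen is never conjugated to a carbonyl group. The step needs C-acylation to win over O-reclosure to the pyranone and over aldol folding: reclosure is reversible whereas aromatisation and chelation of the resulting o-hydroxybenzophenone are not, and the aldol mode would engage the fully substituted future C4a, which cannot aromatise. Methoxide matches both methyl esters, and the MOM ether on the former pyranone 4-oxygen (future O5) is stable to base.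

Step 7
Reactants: 12 methyl (3R)-3-[3-benzoyl-2,4-dihydroxy-6-(methoxymethoxy)-5-(3-methylbut-2-en-1-yl)phenyl]-3-phenylpropanoate
Product: 13 (4R)-8-benzoyl-7-hydroxy-5-(methoxymethoxy)-6-(3-methylbut-2-en-1-yl)-4-phenyl-3,4-dihydro-2H-chromen-2-one
Conditions: PPTS (10 mol %), toluene, 70 °C, 4 Å MS
Reagents that add atoms: none
Why: Acid-catalysed intramolecular transesterification (lactonisation) in which only the C8a hydroxyl can reach the ester, since O5 is capped as the MOM ether and O7 is out of range; the buttressed benzylic carbon favours the six-membered ring and the sieves take up methanol.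

Step 8
Reactants: 13 (4R)-8-benzoyl-7-hydroxy-5-(methoxymethoxy)-6-(3-methylbut-2-en-1-yl)-4-phenyl-3,4-dihydro-2H-chromen-2-one
Product: 14 (4R)-8-benzoyl-5,7-dihydroxy-6-(3-methylbut-2-en-1-yl)-4-phenyl-3,4-dihydro-2H-chromen-2-one
Conditions: NaHSO4·SiO2, CH2Cl2, rt
Reagents that add atoms: none
Why: Acetal hydrolysis of the phenolic MOM ether on a mildly acidic solid in a non-nucleophilic solvent, so the aryl lactone should not be opened (which would allow reclosure onto O5), the prenyl group should not cyclise onto a neighbouring phenol, and C4 is not touched.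

Compound list
1 | 4-hydroxy-6-methyl-2H-pyran-2-one | CC1=CC(O)=CC(=O)O1 | starting material
2 | (E)-cinnamaldehyde | O=C/C=C/c1ccccc1 | starting material
3 | (4R)-7-methyl-4-phenyl-3,4-dihydro-2H,5H-pyrano[4,3-b]pyran-2,5-dione | CC1=CC2=C(C(=O)O1)[C@@H](c1ccccc1)CC(=O)O2 | intermediate (not isolated)
4 | methyl (3R)-3-(4-hydroxy-6-methyl-2-oxo-2H-pyran-3-yl)-3-phenylpropanoate | O=C1OC(C)=CC(O)=C1[C@@H](c1ccccc1)CC(=O)OC | intermediate
5 | methyl (3R)-3-[4-(methoxymethoxy)-6-methyl-2-oxo-2H-pyran-3-yl]-3-phenylpropanoate | O=C1OC(C)=CC(OCOC)=C1[C@@H](c1ccccc1)CC(=O)OC | intermediate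
6 | methyl (3R)-3-[5-bromo-4-(methoxymethoxy)-6-methyl-2-oxo-2H-pyran-3-yl]-3-phenylpropanoate | O=C1OC(C)=C(Br)C(OCOC)=C1[C@@H](c1ccccc1)CC(=O)OC | intermediate
7 | tributyl(3-methylbut-2-en-1-yl)stannane | CCCC[Sn](CCCC)(CCCC)CC=C(C)C | starting material
8 | methyl (3R)-3-[4-(methoxymethoxy)-6-methyl-5-(3-methylbut-2-en-1-yl)-2-oxo-2H-pyran-3-yl]-3-phenylpropanoate | O=C1OC(C)=C(CC=C(C)C)C(OCOC)=C1[C@@H](c1ccccc1)CC(=O)OC | intermediate
9 | N-methoxy-N-methylbenzamide | CON(C)C(=O)c1ccccc1 | starting material
10 | methyl (3R)-3-[4-(methoxymethoxy)-5-(3-methylbut-2-en-1-yl)-2-oxo-6-(2-oxo-2-phenylethyl)-2H-pyran-3-yl]-3-phenylpropanoate | O=C1OC(CC(=O)c2ccccc2)=C(CC=C(C)C)C(OCOC)=C1[C@@H](c1ccccc1)CC(=O)OC | intermediate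
11 | dimethyl (2E,3R)-2-[1-(methoxymethoxy)-2-(3-methylbut-2-en-1-yl)-3,5-dioxo-5-phenylpentylidene]-3-phenylpentanedioate (epimers at the prenyl-bearing carbon, in equilibrium with enol and magnesium enolate forms) | COC(=O)/C(=C(\C(CC=C(C)C)C(=O)CC(=O)c1ccccc1)OCOC)[C@@H](c1ccccc1)CC(=O)OC | intermediate (not isolated)
12 | methyl (3R)-3-[3-benzoyl-2,4-dihydroxy-6-(methoxymethoxy)-5-(3-methylbut-2-en-1-yl)phenyl]-3-phenylpropanoate | COCOc1c(CC=C(C)C)c(O)c(C(=O)c2ccccc2)c(O)c1[C@@H](c1ccccc1)CC(=O)OC | intermediate
13 | (4R)-8-benzoyl-7-hydroxy-5-(methoxymethoxy)-6-(3-methylbut-2-en-1-yl)-4-phenyl-3,4-dihydro-2H-chromen-2-one | CC(C)=CCc1c(O)c(C(=O)c2ccccc2)c2c(c1OCOC)[C@@H](c1ccccc1)CC(=O)O2 | intermediate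
14 | (4R)-8-benzoyl-5,7-dihydroxy-6-(3-methylbut-2-en-1-yl)-4-phenyl-3,4-dihydro-2H-chromen-2-one | CC(C)=CCc1c(O)c(C(=O)c2ccccc2)c2c(c1O)[C@@H](c1ccccc1)CC(=O)O2 | target

Total step count: 8. Longest linear sequence: 8 steps (1 → 14).

Steps most likely to fail

Step 6. Methoxide addition to the lactone carbonyl may be slowed by the substituent on the neighbouring ring carbon. That would leave time for retro-Claisen loss of the benzoyl group from the diketone, for exchange of the MOM acetal by methoxide at the vinylogous carbonate stage, or for simple reclosure to the pyranone. The fallback builds the arene first and sets out from cinnamaldehyde 2. Commercial 2,4,6-trihydroxybenzophenone is C-prenylated at its single type of free ring carbon (prenyl bromide, DBU, THF, 0 °C) to give (2,4,6-trihydroxy-3-(3-methylbut-2-en-1-yl)phenyl)(phenyl)methanone F1. The hydroxyl para to the benzoyl group, the one not hydrogen-bonded to the ketone, is then capped (MOMCl, i-Pr2NEt, CH2Cl2) to give [2,6-dihydroxy-4-(methoxymethoxy)-3-(3-methylbut-2-en-1-yl)phenyl](phenyl)methanone F2. Annulation of 2 onto F2 under the carbene and diphenoquinone conditions of step 1 should let the one unsubstituted ring carbon add to the acyl azolium and the adjacent free hydroxyl take the acyl group, the other neighbour being the MOM ether. This comes back to the route at 13, ahead of step 8.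

Step 4. Oxidative addition and transmetallation may be slow at a bromide flanked by the MOM ether and the methyl group, protodebromination may compete, and the prenyl group may be delivered with allylic transposition. The fallback sets out from 6 and installs the side chain in two stages. Coupling with allyltributylstannane (Pd(PPh3)4, DMF, 90 °C), a smaller partner with no regiochemical ambiguity, should give methyl (3R)-3-[4-(methoxymethoxy)-6-methyl-2-oxo-5-(prop-2-en-1-yl)-2H-pyran-3-yl]-3-phenylpropanoate F3. Olefin cross-metathesis with excess 2-methylbut-2-ene (second-generation Grubbs catalyst, CH2Cl2, 40 °C) then converts the allyl group into prenyl and comes back to the route at 8.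

Step 5. Deprotonation α to the side-chain ester may compete and lead to benzoylation there, or acyl transfer from the amide to the delocalised anion may stall. The fallback sets out from 8 and uses the far more electrophilic aldehyde. The anion (LiN(SiMe3)2, THF, −78 °C) is trapped with benzaldehyde within minutes to give methyl (3R)-3-[6-(2-hydroxy-2-phenylethyl)-4-(methoxymethoxy)-5-(3-methylbut-2-en-1-yl)-2-oxo-2H-pyran-3-yl]-3-phenylpropanoate F4 as a mixture of carbinol epimers. Dess–Martin oxidation (CH2Cl2, NaHCO3, 0 °C) removes the new centre and comes back to the route at 10.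

Further compounds
F1 | step 6 | (2,4,6-trihydroxy-3-(3-methylbut-2-en-1-yl)phenyl)(phenyl)methanone | CC(C)=CCc1c(O)cc(O)c(C(=O)c2ccccc2)c1O
F2 | step 6 | [2,6-dihydroxy-4-(methoxymethoxy)-3-(3-methylbut-2-en-1-yl)phenyl](phenyl)methanone | CC(C)=CCc1c(OCOC)cc(O)c(C(=O)c2ccccc2)c1O
F3 | step 4 | methyl (3R)-3-[4-(methoxymethoxy)-6-methyl-2-oxo-5-(prop-2-en-1-yl)-2H-pyran-3-yl]-3-phenylpropanoate | O=C1OC(C)=C(CC=C)C(OCOC)=C1[C@@H](c1ccccc1)CC(=O)OC
F4 | step 5 | methyl (3R)-3-[6-(2-hydroxy-2-phenylethyl)-4-(methoxymethoxy)-5-(3-methylbut-2-en-1-yl)-2-oxo-2H-pyran-3-yl]-3-phenylpropanoate (carbinol epimers) | O=C1OC(CC(O)c2ccccc2)=C(CC=C(C)C)C(OCOC)=C1[C@@H](c1ccccc1)CC(=O)OC
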